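One turnover per second per enzyme is the unit to reckon in here.

| setting | cedar | elm | flask |
|---|---|---|---|
| starting material | 20 mM (in portions, 2) | 20 mM (in portions, 2) | 20 mM (in portions, 2) |
| second substrate | 2.8 equiv | 4.4 equiv | 2.00 equiv |
| enzyme | 0.1 mol% | 0.1 mol% | 0.1 mol% |
| remark | run made earlier; portions every 80 s | run made earlier; portions every 80 s | the portions of starting material follow each other after 80 s, the first at the start |
| time |  |  | 2.5 min |

- cedar (time / min: target / %, starting material / %): 0.333: 7, 46; 0.833: 13, 38; 1.50: 21, 77; 2.50: 33, 62
- elm (time / min: target / %, starting material / %): 0.200: 2, 47; 0.500: 6, 43; 1.00: 9, 35; 2.50: 32, 65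

(scatter of a reading: 2 percentage points)

1. amount of target in percent of the starting material charged, at 30 s, 80 s and 2.5 min

1. Starting material is the limiting reagent of the flask, with 2.00 equiv of second substrate against it. Its balance reads [starting material] + [target] = what has been added so far. The last readings sum to 95.0 % in the cedar run and 97.0 % in the elm run, so you can follow target alone.

2. Divide target, as a fraction of the charge, by the enzyme loading and the time. The cedar run gives 2.20 s⁻¹ and the elm run 2.13 s⁻¹. Call this the mean turnover rate, the usual turnover frequency. The two rest on readings of 33 % and 32 % with a scatter of 2 percentage points, so they cannot be told apart.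

3. Early on they part. Up to 0.833 min the cedar run turns over at 2.60 s⁻¹, and up to 1.00 min the elm run is slower than that, at 1.50 s⁻¹. Their ratio of 1.73 stands near the inverse ratio of equivalents, 1.57, as if second substrate competed for enzyme while [starting material] is low. Scaled inversely to the flask, the cedar rate becomes 3.64 s⁻¹.

4. That scaling is the weak link. From those readings to the end, the cedar run gives 2.00 s⁻¹ and the elm run 2.56 s⁻¹, the opposite order. So I treat it as an upper bound and take the middle, 3.12 s⁻¹, before the second portion, and the mean 2.28 s⁻¹ after it.

5. My reckoning for the flask is 9.36 %, 25.0 % and 40.9 %.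

The forecast says 6 %, 16 % and 30 %, on the ground that “These effects roughly offset”. At the last time my figure is higher than the forecast.

    starting material + enzyme ⇌ complex A (K = 4300 L mol⁻¹, k = 1910 L mol⁻¹ s⁻¹)
    complex A → enzyme + target (k = 5.13 s⁻¹)
    second substrate + enzyme ⇌ complex B (K = 41.0 L mol⁻¹, k = 2930 L mol⁻¹ s⁻¹)
    complex B → enzyme + second product (k = 1.57 s⁻¹)
    enzyme ⇌ dormant form (K = 22.0, k = 0.00872 s⁻¹)

The flask gives 8.21 %, 19.7 % and 39.4 %, a mean turnover rate of 2.63 s⁻¹, higher than the 2.20 s⁻¹ read from the single cedar reading of 33 %; divided by 5.13 s⁻¹, the flask's rate means complex A held 51.3 % of the catalyst on average. After 2.50 min in the flask, enzyme enters complex A at 0.20 of its forward rate into complex B, yet complex A stands at 50.2 % and complex B at 18.9 %.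

Readings and results stem from a simulated flask with made-up constants; scatter was added.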